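Over 5.0 h, four flasks of E with the activator G and J differ in when E or G goes in, and you want the ring L at the end.

| flask | E | G | J | remark | time |
|---|---|---|---|---|---|
| Thursday's | 0.020 M | 2 equiv | 6 mM | run made earlier |  |
| Wednesday's | 0.030 M | 2 equiv | 6 mM | run made earlier |  |
| winter | 0.020 M (fed, over 50 min) | 2.00 equiv | 6.00 mM | all else is in the flask from the start; the feed brings no volume worth counting | 5.0 h |
| midnight | 0.020 M | 2.00 equiv | 6.00 mM | everything together at the start | 5.0 h |
| spring | 0.020 M | 2.00 equiv (fed, over 3.0 h) | 6.00 mM | all else is in the flask from the start; the feed brings no volume worth counting | 5.0 h |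
| dusk | 0.020 M (fed, over 3.0 h) | 2.00 equiv | 6.00 mM | all else is in the flask from the start; the feed brings no volume worth counting | 5.0 h |

Thursday's run (percent of the E charged)

| time / h | L / % |
|---|---|
| 0.250 | 0.2 |
| 0.333 | 0.3 |
| 0.500 | 0.7 |
| 0.833 | 3.4 |
| 1.33 | 6.7 |
| 2.00 | 11.0 |
| 3.00 | 18.0 |

Wednesday's run (percent of the E charged)

| time / min | L / % |
|---|---|
| 4.00 | 0.5 |
| 8.00 | 0 |
| 12.0 | 0 |
| 15.0 | 0.5 |
| 20.0 | 0.6 |
| 25.0 | 1.2 |
| 30.0 | 1.9 |

(scatter of a reading: 0.3 percentage points)

* the flask that comes out highest in amount of L, in percent of the E charged, or "all alike" when all lie within 1.5 percentage points (winter / midnight / spring / dusk / all alike)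
* L at the end, in percent of the E charged, winter
* L at the end, in percent of the E charged, midnight
* L at the end, in percent of the E charged, spring
* L at the end, in percent of the E charged, dusk



The two earlier runs look contradictory. At 0.500 h, Wednesday's run, charged 1.50 times as strongly, reads 2.71 times the fraction of Thursday's run, yet its late slope reads 0.0780 h⁻¹ of the charge, against 0.0674 h⁻¹ in Thursday's run.

So work with the fraction not yet L. In Thursday's run, its logarithm falls between 0.833 h and 3.00 h at 0.0756 h⁻¹. This reading is your L clock, an apparent first-order constant. Run the readings backward on it, and Thursday's clock starts at 0.376 h and Wednesday's at 0.246 h. These two readings of the induction period stand in a ratio of 1.53, beside a ratio of charges of 1.50, so on these readings you can put the contradiction in the start and keep one clock.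

Take the start as a set number of hours of full G. Midnight, charged like Thursday's run, then starts at 0.376 h, while spring, with G arriving evenly, starts at 1.50 h. Your reckoning gives 29.5% for midnight and 23.2% for spring.

The forecast gives 29.5% for midnight, 28.5% for winter, 23% for dusk and 22% for spring, the last differing from your figure. In its words: “Midnight is highest, narrowly over winter.”

Midnight ends highest at 27.5%, with winter at 25.8%, dusk at 20.5% and spring at 20.2%. At 5.00 h, midnight's part not yet L is spread over E at 9.85%, the intermediate D at 18.0% and the side product Z at 24.2%, among others, which one clock doesn't show. From the same starts, midnight's L asks for a clock of 0.0695 h⁻¹ and spring's for 0.0645 h⁻¹, both below 0.0756 h⁻¹.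

    E + G → D (k = 0.246 M⁻¹ min⁻¹)
    D → L (k = 0.00358 min⁻¹)
    E + D → Q (k = 0.154 M⁻¹ min⁻¹)
    D → Z (k = 0.00315 min⁻¹)
    J + D → X (k = 0.105 M⁻¹ min⁻¹)

For the neighbour of midnight with 0.012 M of E, equivalents held, your start scaled with the charge reckons to 0.626 h and the clock gives 28.2%. The computed flask gives 23.1%, with 22.9% of E still there.

The earlier runs and the new flask were generated by integration with constants of no real substance; scatter was added.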